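The plan cuts C6–C7 (germacrane numbering), the bond shared by the ten-membered carbocycle and the α-methylene-γ-lactone. This exploits one feature: C6 bears the lactone oxygen and C7 bears the C11(=C13)–C12 acrylate, so a C6 enal and a C13 allylic bromide are latent partners. A single chromium-mediated operation forms C6–C7, unveils the C11=C13 methylene, closes the carbocycle and sets C6 and C7. The C6 alkoxide then closes the lactone on C12. The precursor is an open chain carrying the Z-enal, the preset (1R,10S)-epoxide with its C14 alcohol silylated, an (8R)-silyl ether chosen as a poor leaving group, and a (Z)-2-(bromomethyl)enoate.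

Key step: step 16

Remark: germacrane numbering is used for all intermediates (C1–C10 ring carbons, C11–C13 acrylate, C14 on C10, C15 on C4). The allylchromium intermediate is assumed to interconvert its C7=C11 geometries faster than it adds to the aldehyde.

Step 1
Reactants: 1 nerol
Product: 2 neryl 4-methoxybenzyl (PMB) ether (C6–OPMB, Z-C4=C5)
Conditions: NaH, PMBCl, nBu4NI (cat.), THF–DMF, 0 °C → rt
Reagents that add atoms: 4-methoxybenzyl chloride, COc1ccc(CCl)cc1
Why: Williamson etherification of the primary allylic alkoxide; the PMB ether tolerates the later base, hydride, peroxide and silylation steps and can be removed oxidatively without touching silyl ethers or the epoxide.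

Step 2
Reactants: 2 neryl PMB ether
Product: 3 distal (isopropylidene) epoxide of 2, racemic at the secondary epoxide carbon (future C1)
Conditions: mCPBA (1 equiv), CH2Cl2, −20 °C
Reagents that add atoms: 3-chloroperoxybenzoic acid, O=C(OO)c1cccc(Cl)c1
Why: Prilezhaev epoxidation should prefer the more electron-rich distal alkene because C4=C5 is deactivated by its allylic oxygen; the new stereocentre is destroyed in step 3.

Step 3
Reactants: 3 distal epoxide
Product: 5 (4Z)-6-(4-methoxybenzyloxy)-4-methylhex-4-enal (C1 aldehyde, C1–C6 plus C15), via vicinal diol 4 (not isolated)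
Conditions: H5IO6, THF–H2O, 0 °C
Reagents that add atoms: water, O
Why: Acid-assisted epoxide hydrolysis followed by Malaprade glycol cleavage removes the isopropylidene carbons as acetone and leaves C1 as the aldehyde without disturbing the Z-alkene.

Step 4
Reactants: 6 methyl bis(2,2,2-trifluoroethyl)phosphonoacetate; 7 allyl bromide
Product: 8 methyl 2-[bis(2,2,2-trifluoroethoxy)phosphoryl]pent-4-enoate (racemic)
Conditions: NaH, THF, 0 °C; then 7, rt
Reagents that add atoms: none
Why: SN2 C-alkylation of the stabilised phosphonate carbanion by a reactive allylic halide, with a slight excess of 6 to limit double alkylation; the stereocentre is lost in step 5.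

Step 5
Reactants: 5 C1 aldehyde; 8 α-allyl phosphonate
Product: 9 methyl (2Z,6Z)-2-allyl-8-(4-methoxybenzyloxy)-6-methylocta-2,6-dienoate (C14 ester cis to the C2 chain)
Conditions: KN(SiMe3)2, 18-crown-6, THF, −78 °C
Reagents that add atoms: none
Why: Still–Gennari variant of the Horner–Wadsworth–Emmons olefination; the electron-poor phosphonate under dissociating conditions eliminates kinetically to the Z-enoate, which places C2 and C14 on the same side of C1=C10 as the target epoxide requires.

Step 6
Reactants: 9 Z-enoate
Product: 10 (2Z,6Z)-2-allyl-8-(4-methoxybenzyloxy)-6-methylocta-2,6-dien-1-ol (free C14 alcohol)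
Conditions: iBu2AlH, CH2Cl2, −78 °C; aq. potassium sodium tartrate
Reagents that add atoms: none
Why: 1,2-Reduction of the conjugated ester by two hydride equivalents gives the allylic alcohol with retention of alkene geometry, and ethers and isolated alkenes are inert.

Step 7
Reactants: 10 Z-allylic alcohol
Product: 11 (1R,10S)-epoxy alcohol, [(2S,3R)-2-allyl-3-{(3Z)-5-(4-methoxybenzyloxy)-3-methylpent-3-en-1-yl}oxiran-2-yl]methanol
Conditions: Ti(OiPr)4, L-(+)-diethyl tartrate, tBuOOH, 4 Å MS, CH2Cl2, −20 °C
Reagents that add atoms: tert-butyl hydroperoxide, CC(C)(C)OO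
Why: Sharpless asymmetric epoxidation acts only on the alkene of the free allylic alcohol; L-(+)-tartrate gives (2S,3R)-epoxy alcohols from Z-allylic alcohols, which sets C10 as S and C1 as R, and syn oxygen transfer keeps C2 and C14 cis.

Step 8
Reactants: 11 epoxy alcohol
Product: 12 C14 tert-butyldimethylsilyl (TBS) ether of 11
Conditions: TBSCl, imidazole, DMF, 0 °C → rt
Reagents that add atoms: tert-butyldimethylsilyl chloride, CC(C)(C)[Si](C)(C)Cl
Why: Imidazole-promoted silylation forms no free alkoxide, so Payne rearrangement is avoided, and TBS is orthogonal to both the C6 PMB ether and the later C8 triethylsilyl ether.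

Step 9
Reactants: 12 terminal alkene
Product: 14 (8R)-7,8-diol, via 7,8-bis(pinacolboronate) 13 (not isolated)
Conditions: Pt(dba)3 (cat.), chiral TADDOL-derived phenylphosphonite (the enantiomer that turns 1-alkenes into (R)-1,2-diols), B2pin2, THF, 60 °C; then NaOH, H2O2, 0 °C → rt
Reagents that add atoms: bis(pinacolato)diboron (boryl groups of 13 only), CC1(C)OB(OC1(C)C)B2OC(C)(C)C(C)(C)O2; hydrogen peroxide, OO
Why: Platinum-catalysed enantioselective syn-1,2-diboration accepts only monosubstituted alkenes, so the more electron-rich C4=C5 alkene, which an osmium reagent would attack first, stays intact; the ligand fixes the C8–B bond and peroxide oxidation replaces both C–B bonds by C–O with retention to give 8R.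

Step 10
Reactants: 14 diol
Product: 15 7,8-bis(triethylsilyl) (TES) ether
Conditions: TESCl, imidazole, DMAP (cat.), CH2Cl2, 0 °C → rt
Reagents that add atoms: chlorotriethylsilane, CC[Si](Cl)(CC)CC
Why: Exhaustive silylation under mild base protects both hydroxyls in one operation and prepares the primary/secondary differentiation of step 11.

Step 11
Reactants: 15 bis-TES ether
Product: 16 (8R)-8-triethylsilyloxy C7 aldehyde
Conditions: (COCl)2, DMSO, CH2Cl2, −78 → −40 °C; Et3N, −78 °C → rt
Reagents that add atoms: none
Why: Under Swern conditions the chlorosulfonium salt cleaves the unhindered primary TES ether and oxidises it directly to the aldehyde, a known selective oxidative desilylation that leaves secondary TES, primary TBS, PMB and the epoxide alone and keeps C8 intact at low temperature.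

Step 12
Reactants: 16 α-silyloxy aldehyde; 17 methyl acrylate
Product: 18 Morita–Baylis–Hillman adduct, methyl 2-methylene-3-hydroxy ester (C7 carbinol as an epimer mixture, 8R)
Conditions: 17 (excess), quinuclidine, MeOH (sub-stoichiometric), rt
Reagents that add atoms: none
Why: Morita–Baylis–Hillman reaction joins C7 to C11, helped by the inductively activated α-oxy aldehyde; the C7 configuration does not matter because it is erased in step 13.

Step 13
Reactants: 18 Baylis–Hillman adduct
Product: 19 (Z)-2-(bromomethyl)enoate (C7=C11, C8 trans to the ester, C13–Br), C6–OPMB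
Conditions: NBS, Me2S, CH2Cl2, 0 °C → rt
Reagents that add atoms: N-bromosuccinimide, O=C1CCC(=O)N1Br
Why: Corey–Kim-type activation of the hydroxyl as an alkoxysulfonium salt followed by SN2′ attack of bromide at C13 converges both C7 epimers on the favoured Z-bromide under essentially neutral conditions that spare the epoxide.

Step 14
Reactants: 19 PMB ether bromide
Product: 20 C6 allylic alcohol bromide
Conditions: DDQ, CH2Cl2–pH 7 buffer, 0 °C
Reagents that add atoms: none
Why: Oxidative PMB cleavage by hydride abstraction from the electron-rich benzyl ether is neutral and orthogonal to both silyl ethers, the epoxide and the allylic bromide.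

Step 15
Reactants: 20 Z-allylic alcohol
Product: 21 cyclisation precursor: Z-enal, (1R,10S)-epoxide, 14-OTBS, (8R)-OTES, (Z)-2-(bromomethyl)enoate
Conditions: MnO2, CH2Cl2, rt
Reagents that add atoms: none
Why: Heterogeneous, neutral allylic oxidation with MnO2 keeps the Z geometry of neral-type enals; placing it last means the isomerisation-prone enal is used at once.

Step 16
Reactants: 21 Z-enal allylic bromide
Product: 24 ten-membered trans-fused α-methylene-γ-lactone with 8-OTES and 14-OTBS, via allylchromium dichloride 22 (not isolated), via ring-closed chromium alkoxide 23 (not isolated)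
Conditions: CrCl2 (10 equiv), 4 Å MS, THF–DMF (4:1), rt; 21 added by syringe pump (final 2 mM); aqueous work-up
Reagents that add atoms: chromium dichloride (its atoms stay only in 22 and 23), Cl[Cr]Cl
Why: Two equivalents of divalent chromium reduce the C13–Br bond by successive one-electron transfers to the allylchromium dichloride 22 (trivalent chromium), which adds to the C6 aldehyde through its γ-carbon C7 (SE2′) in a six-membered Zimmerman–Traxler chair; this is an intramolecular Nozaki–Hiyama allylation with a 2-(alkoxycarbonyl)allyl halide, a known entry to medium-ring α-methylene lactones. The carbocycle closes by 10-exo-trig addition to the aldehyde, leaving C11=C13 exocyclic, and the lactone closes by 5-exo-trig addition–elimination of the C6 chromium alkoxide 23 at the C12 methyl ester. The C6/C7 relationship is set by the chair: 22 interconverts its C7=C11 isomers by 1,3-metal shift and should react through the isomer with C8 trans to CH2Cr, so C5 and C8 are both equatorial and the anti adduct, hence the trans-fused lactone, is expected. The face of C7 is set by C8: allylic strain with the C12 ester holds H8 in the allyl plane, the C8–C9 bond of the tether stands anti to the forming bond and the silyloxy group points outward, which corresponds to the target's C7/C8 relationship, while the preset epoxide and Z-alkene restrict the tether. The step needs C–Br reduction ahead of enal reduction or epoxide opening, γ- over α-attack (which would give a twelve-membered ring), ring closure ahead of dimerisation, and addition ahead of 1,4-loss of the C8 oxygen. These are secured by the fast reduction of allylic bromides, the closed transition state, slow addition at high dilution and the poor leaving-group ability of the silyl ether, and the neutral aprotic medium protects the Z-enal.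

Step 17
Reactants: 24 bis-silylated lactone
Product: 25 C8 alcohol (14-OTBS retained)
Conditions: PPTS (cat.), MeOH–CH2Cl2, 0 °C
Reagents that add atoms: none
Why: Acid-catalysed methanolysis discriminates by silyl size, the secondary TES ether being far more labile than the neopentyl-type primary TBS ether, and the mild non-basic medium avoids lactone migration from O6 to O8 and epoxide opening.

Step 18
Reactants: 25 C8 alcohol
Product: 26 C8 isobutyrate (14-OTBS)
Conditions: (iPrCO)2O, DMAP (cat.), Et3N, CH2Cl2, 0 °C → rt
Reagents that add atoms: isobutyric anhydride, CC(C)C(=O)OC(=O)C(C)C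
Why: DMAP-catalysed acylation of the hindered secondary alcohol with retention at C8, under weak base and short contact so that neither relactonisation nor conjugate addition to the methylene lactone should compete.

Step 19
Reactants: 26 silyl ether
Product: 27 target CNP0247143.1, (1R,6R,7R,8R,10S)
Conditions: Et3N·3HF, MeCN, rt
Reagents that add atoms: none
Why: Fluoride-driven desilylation with a nearly neutral amine–HF complex frees the C14 alcohol without forming an alkoxide, so Payne rearrangement, acyl migration, epoxide opening and attack on the lactone are not expected.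

Compound list
1 | nerol, (2Z)-3,7-dimethylocta-2,6-dien-1-ol | CC(C)=CCC/C(C)=C\CO | starting material
2 | neryl 4-methoxybenzyl ether | COc1ccc(COC/C=C(/C)CCC=C(C)C)cc1 | intermediate
3 | distal epoxide of 2 (racemic) | COc1ccc(COC/C=C(/C)CCC2OC2(C)C)cc1 | intermediate
4 | vicinal diol from 3 (racemic, not isolated) | COc1ccc(COC/C=C(/C)CCC(O)C(C)(C)O)cc1 | intermediate
5 | (4Z)-6-(4-methoxybenzyloxy)-4-methylhex-4-enal | COc1ccc(COC/C=C(/C)CCC=O)cc1 | intermediate
6 | methyl bis(2,2,2-trifluoroethyl)phosphonoacetate | COC(=O)CP(=O)(OCC(F)(F)F)OCC(F)(F)F | starting material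
7 | allyl bromide | C=CCBr | starting material
8 | methyl 2-[bis(2,2,2-trifluoroethoxy)phosphoryl]pent-4-enoate (racemic) | C=CCC(C(=O)OC)P(=O)(OCC(F)(F)F)OCC(F)(F)F | intermediate
9 | methyl (2Z,6Z)-2-allyl-8-(4-methoxybenzyloxy)-6-methylocta-2,6-dienoate | COc1ccc(COC/C=C(/C)CC/C=C(/CC=C)C(=O)OC)cc1 | intermediate
10 | (2Z,6Z)-2-allyl-8-(4-methoxybenzyloxy)-6-methylocta-2,6-dien-1-ol | COc1ccc(COC/C=C(/C)CC/C=C(/CC=C)CO)cc1 | intermediate
11 | (1R,10S)-epoxy alcohol | COc1ccc(COC/C=C(/C)CC[C@H]2O[C@]2(CO)CC=C)cc1 | intermediate
12 | 14-O-TBS ether of 11 | COc1ccc(COC/C=C(/C)CC[C@H]2O[C@]2(CO[Si](C)(C)C(C)(C)C)CC=C)cc1 | intermediate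
13 | 7,8-bis(pinacolboronate), 8S by CIP rank, same spatial arrangement as 8R in 14 (not isolated) | COc1ccc(COC/C=C(/C)CC[C@H]2O[C@]2(CO[Si](C)(C)C(C)(C)C)C[C@@H](B3OC(C)(C)C(C)(C)O3)CB4OC(C)(C)C(C)(C)O4)cc1 | intermediate
14 | (1R,8R,10S)-7,8-diol | COc1ccc(COC/C=C(/C)CC[C@H]2O[C@]2(CO[Si](C)(C)C(C)(C)C)C[C@@H](O)CO)cc1 | intermediate
15 | 7,8-bis-TES ether | COc1ccc(COC/C=C(/C)CC[C@H]2O[C@]2(CO[Si](C)(C)C(C)(C)C)C[C@@H](O[Si](CC)(CC)CC)CO[Si](CC)(CC)CC)cc1 | intermediate
16 | (8R)-8-OTES C7 aldehyde | COc1ccc(COC/C=C(/C)CC[C@H]2O[C@]2(CO[Si](C)(C)C(C)(C)C)C[C@@H](O[Si](CC)(CC)CC)C=O)cc1 | intermediate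
17 | methyl acrylate | C=CC(=O)OC | starting material
18 | Baylis–Hillman adduct (C7 epimers) | COc1ccc(COC/C=C(/C)CC[C@H]2O[C@]2(CO[Si](C)(C)C(C)(C)C)C[C@@H](O[Si](CC)(CC)CC)C(O)C(=C)C(=O)OC)cc1 | intermediate
19 | (Z)-2-(bromomethyl)enoate, C6–OPMB | COc1ccc(COC/C=C(/C)CC[C@H]2O[C@]2(CO[Si](C)(C)C(C)(C)C)C[C@@H](O[Si](CC)(CC)CC)/C=C(/C(=O)OC)CBr)cc1 | intermediate
20 | C6 allylic alcohol bromide | OC/C=C(/C)CC[C@H]1O[C@]1(CO[Si](C)(C)C(C)(C)C)C[C@@H](O[Si](CC)(CC)CC)/C=C(/C(=O)OC)CBr | intermediate
21 | cyclisation precursor, Z-enal bromide | O=C/C=C(/C)CC[C@H]1O[C@]1(CO[Si](C)(C)C(C)(C)C)C[C@@H](O[Si](CC)(CC)CC)/C=C(/C(=O)OC)CBr | intermediate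
22 | allylchromium dichloride, drawn as the reactive isomer with C8 trans to CH2Cr (not isolated) | O=C/C=C(/C)CC[C@H]1O[C@]1(CO[Si](C)(C)C(C)(C)C)C[C@@H](O[Si](CC)(CC)CC)/C=C(\C(=O)OC)C[Cr](Cl)Cl | intermediate
23 | ring-closed C6 chromium alkoxide of the hydroxy ester (not isolated) | Cl[Cr](Cl)O[C@@H]1/C=C(/C)CC[C@H]2O[C@]2(CO[Si](C)(C)C(C)(C)C)C[C@@H](O[Si](CC)(CC)CC)[C@H]1C(=C)C(=O)OC | intermediate
24 | trans-fused α-methylene lactone, 8-OTES, 14-OTBS (H6/H7 trans; C7 reads S here only because silicon raises the rank of C8) | C=C1C(=O)O[C@@H]2/C=C(/C)CC[C@H]3O[C@]3(CO[Si](C)(C)C(C)(C)C)C[C@@H](O[Si](CC)(CC)CC)[C@@H]12 | intermediate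
25 | C8 alcohol, 14-OTBS | C=C1C(=O)O[C@@H]2/C=C(/C)CC[C@H]3O[C@]3(CO[Si](C)(C)C(C)(C)C)C[C@@H](O)[C@@H]12 | intermediate
26 | C8 isobutyrate, 14-OTBS | C=C1C(=O)O[C@@H]2/C=C(/C)CC[C@H]3O[C@]3(CO[Si](C)(C)C(C)(C)C)C[C@@H](OC(=O)C(C)C)[C@@H]12 | intermediate
27 | CNP0247143.1, (1R,6R,7R,8R,10S) | C=C1C(=O)O[C@@H]2/C=C(/C)CC[C@H]3O[C@]3(CO)C[C@@H](OC(=O)C(C)C)[C@@H]12 | target

Total step count: 19. Longest linear sequence: 18 steps (steps 1–3 and 5–19, from nerol).

Steps most likely to fail

1. Step 16.
- **What may go wrong:** addition through a chair with C8 axial (syn addition), attack on the wrong face of C7, 1,4-elimination of the C8 silyloxy group from the allylchromium, Z-to-E isomerisation of the enal on the Lewis-acidic chromium salts, or intermolecular coupling.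
- **Fallback:** it sets out from 16 and rejoins at 24. It replaces the reductively made, configurationally mobile allylmetal by an isolable allylboronate of fixed geometry, which cannot eliminate and needs no reductant. Ohira–Bestmann homologation of 16 (dimethyl (1-diazo-2-oxopropyl)phosphonate, K2CO3, MeOH) should give the terminal alkyne F1. LiN(SiMe3)2 and then ClCO2Me give the ynoate F2. Syn-hydroalumination (iBu2AlH, HMPA, THF) and capture of the α-alumino acrylate with ICH2Bpin give the 2-(borylmethyl)enoate F3, in which C8 is trans to CH2B. DDQ frees the allylic alcohol F4 and MnO2 gives the enal boronate F5. On warming in dilute toluene, F5 should close C6–C7 through the closed chair of an allylboration, where the anti outcome is dictated by the fixed alkene geometry. The borate alkoxide then lactonises to 24.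

2. Step 12.
- **What may go wrong:** slow turnover leaves the α-silyloxy aldehyde in contact with the amine for a long time, so epimerisation at C8 and loss of the TES group may compete.
- **Fallback:** it sets out from 16 and rejoins at 18. The amine-catalysed coupling is replaced by a preformed vinylmetal. Methyl propiolate is hydroaluminated (iBu2AlH, HMPA, THF, 0 °C) to methyl 2-(diisobutylalumanyl)acrylate F6. F6 adds 1,2 to 16 at low temperature without any base and gives 18 after aqueous work-up.

3. Step 9.
- **What may go wrong:** weak catalyst control next to the quaternary C10 (poor facial selectivity at C8) or catalyst inhibition by the polyoxygenated substrate.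
- **Fallback:** it sets out from 12 and rejoins at 14. The two oxygens are introduced one after the other. 9-BBN hydroborates only the monosubstituted alkene, and NaOH/H2O2 gives the primary alcohol F7. Dess–Martin periodinane gives the C7 aldehyde F8. L-Proline-catalysed α-aminoxylation with nitrosobenzene sets 8R in the α-anilinooxy aldehyde F9, which NaBH4 reduces in the same flask to the anilinooxy alcohol F10. CuSO4 in MeOH cleaves the N–O bond to give 14.

Further compounds
F1 | step 16 | (8R)-8-OTES terminal alkyne (C7≡C11–H) | COc1ccc(COC/C=C(/C)CC[C@H]2O[C@]2(CO[Si](C)(C)C(C)(C)C)C[C@@H](O[Si](CC)(CC)CC)C#C)cc1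
F2 | step 16 | methyl ynoate (C7≡C11–C12) | COc1ccc(COC/C=C(/C)CC[C@H]2O[C@]2(CO[Si](C)(C)C(C)(C)C)C[C@@H](O[Si](CC)(CC)CC)C#CC(=O)OC)cc1
F3 | step 16 | 2-(pinacolborylmethyl)enoate, C8 cis to ester and trans to CH2B, C6–OPMB | COc1ccc(COC/C=C(/C)CC[C@H]2O[C@]2(CO[Si](C)(C)C(C)(C)C)C[C@@H](O[Si](CC)(CC)CC)/C=C(\C(=O)OC)CB3OC(C)(C)C(C)(C)O3)cc1
F4 | step 16 | C6 allylic alcohol allylboronate | OC/C=C(/C)CC[C@H]1O[C@]1(CO[Si](C)(C)C(C)(C)C)C[C@@H](O[Si](CC)(CC)CC)/C=C(\C(=O)OC)CB2OC(C)(C)C(C)(C)O2
F5 | step 16 | Z-enal allylboronate | O=C/C=C(/C)CC[C@H]1O[C@]1(CO[Si](C)(C)C(C)(C)C)C[C@@H](O[Si](CC)(CC)CC)/C=C(\C(=O)OC)CB2OC(C)(C)C(C)(C)O2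
F6 | step 12 | methyl 2-(diisobutylalumanyl)acrylate | C=C(C(=O)OC)[Al](CC(C)C)CC(C)C
F7 | step 9 | C7 primary alcohol (C8 unoxidised) | COc1ccc(COC/C=C(/C)CC[C@H]2O[C@]2(CO[Si](C)(C)C(C)(C)C)CCCO)cc1
F8 | step 9 | C7 aldehyde (C8 unoxidised) | COc1ccc(COC/C=C(/C)CC[C@H]2O[C@]2(CO[Si](C)(C)C(C)(C)C)CCC=O)cc1
F9 | step 9 | (8R)-8-anilinooxy C7 aldehyde | COc1ccc(COC/C=C(/C)CC[C@H]2O[C@]2(CO[Si](C)(C)C(C)(C)C)C[C@@H](ONc3ccccc3)C=O)cc1
F10 | step 9 | (8R)-8-anilinooxy C7 alcohol | COc1ccc(COC/C=C(/C)CC[C@H]2O[C@]2(CO[Si](C)(C)C(C)(C)C)C[C@@H](ONc3ccccc3)CO)cc1
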